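## The problem

CNP0221531.1 (28) is a cyclohexene of the mulberry Diels–Alder type. A 1-methylcyclohexene carries, on three contiguous sp3 carbons, a 2-arylbenzofuran (C3), a 2,4-dihydroxybenzoyl group (C4) and a 2,4-dihydroxyphenyl group (C5). Throughout, C1 is the methyl-bearing alkene carbon, C2 the alkene CH and C6 the ring CH2; the benzofuran keeps its own numbers.

The configuration is (3R,4R,5S), all-trans, so every substituent can be equatorial on the half-chair. C4 is α to the ketone and epimerisable, C3 is benzylic and allylic, and only C5 is configurationally inert. C5 is therefore the place to introduce absolute configuration and to let it steer C3 and C4 under equilibrating conditions.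

The carbocycle sits on benzofuran C5, the carbon between the 4-OH and the 6-OH. The same ring offers C7 as a second nucleophilic site, so regiocontrol is needed. Six phenols, a trisubstituted alkene that can add a neighbouring phenol under strong acid, and a ketone flanked by ortho-hydroxyaryl groups exclude harsh acid, oxidants and hydrogenolysis late in the route.

The feature exploited is that C3 is bonded to benzofuran C5 (ortho to O4) and is allylic to C1=C2. O4, benzofuran C4 and C5, C3, C2 and C1 are thus the six atoms of a latent 2H-chromene with C1 as its quaternary O-bearing carbon. The isomer of the target with O4–C1 closed and C3–C4 open is a benzofuran-fused 2-methyl-2H-chromene with an aryl ketone side chain.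

## Retrosynthesis

**28 from 26.** Only O–C and O–Si bonds are cut. The four phenols of the two resorcinol rings are MOM ethers, the benzofuran 6-OH and the 3-hydroxyphenyl OH are triisopropylsilyl ethers, and the 4-OH is free. MOM survives the organolithium, hydride and amine steps on the ketone side. The silyl ethers survive the acid needed to build the benzofuran and mark O6 as different from O4. Acetates or benzyl ethers would not survive the aryllithium chemistry or would need hydrogenolysis next to the ring alkene. The forward reaction is fluoride, then dilute methanolic acid, on a compound whose C4 centre is already trans.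

**26 from 24 (key disconnection).** The C3–C4 bond is cut and O4 is joined to C1, which gives chromene 24, an isomer of 26. Cutting C3–benzofuran C5 instead (allyl cation plus phenol) would leave the C5/C7 regiochemistry open. Cutting C2–C3 and C4–C5 is the cycloaddition discussed under the alternatives. Compound 24 lacks the carbocycle and two of the three stereocentres; its quaternary carbon is a stereocentre of no consequence. The forward step must open the chromene to the vinyl ortho-quinone methide with C6 cis to C3 across C1=C2, the (2Z) isomer 25, add the ketone enol to C3 and deliver the all-trans ring.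

**24 from 12 and 22.** The C3–benzofuran C5 bond and the O4–C1 bond are cut, which is a formal [3+3] union of a phenol with a β,β-disubstituted enal. Condensation first gives the quinone methide with the chain geometry of the enal, the (2E) isomer 23, which cannot reach C3 with its ketone arm and simply closes to the pyran. In 22 the only free position ortho to the free 4-OH is C5. Attack at C7 cannot close a pyran because O6 is silylated, so only one chromene can form. The precursors are an open-chain keto-enal with one stereocentre and an achiral benzofuranol. The forward reaction must be mild enough to spare the enolisable aryl ketone of 12.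

**12 from 6 and 8 (through 10 and 11).** The aryl–carbonyl bond is cut. Aryllithium 9, made from bromide 8, adds to the aldehyde of 6. The ester end is then reduced, and one oxidant takes the benzylic and allylic alcohols of diol 11 to the ketone and the enal together. Addition to an aldehyde is preferred to acylation chemistry because it is selective over the hindered enoate at low temperature. The price is two redox steps, which are shared between both chain ends.

**6 from 3 and 5.** The C5–C6 bond is cut: a vinylogous Mukaiyama–Michael addition of silyl dienolate 5 to enal 3 under iminium catalysis. It builds the whole 1,7-dioxygenated chain and sets C5 in one step. A chalcone acceptor would deliver 12 more directly, but a catalytic asymmetric version with an acyclic dienolate is not established for enones. The enal version is a known reaction type, and that is judged worth three extra steps.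

**3 from 1, 5 from 4, 8 from 7.** These are protecting-group and homologation steps only: aldehyde 1 is protected to 2 and extended by a Wittig reaction, ester 4 is converted to its silyl dienolate, and bromoresorcinol 7 is protected.

**22 from 18 and 20.** The bond from the iodine-bearing carbon of 18 (benzofuran C3a) to the alkyne (C3) and the O1–C2 bond are cut: a Sonogashira coupling followed by 5-endo cyclisation. Because 18 is symmetric, either hydroxyl closes the furan and the other becomes the free 4-OH, with the silyl ether ending at O6. The O4/O6 distinction is thus made by symmetry, not by a selective protection of a benzofurandiol. The forward reaction is the domino coupling–cyclisation of an ortho-iodophenol with alkyne 20, passing through alkynylresorcinol 21.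

**18 from 13 (through 14, 15, 17).** The C–I bond is cut back to a C–H bond. The iodine is placed by directed ortho-metalation between two MOM ethers of 15, through aryllithium 16; the bulky, non-coordinating silyl ether blocks the other positions. Electrophilic iodination of a phloroglucinol monoether would not distinguish the sites. The cost is a statistical bis-protection of phloroglucinol 13 to 14 and a later acid step that removes the directing groups.

## Roads not taken

**Alternative 1:** The ring is cut at C4–C5 and at the C1=C2 double bond. In the forward sense methyl 4-(dimethoxyphosphoryl)-3-oxobutanoate A1 adds through its doubly activated carbon to (3E)-4-[2,4-bis(methoxymethoxy)phenyl]but-3-en-2-one A2 under a primary-amine cinchona catalyst. Its phosphonate carbon then olefinates the methyl ketone to give cyclohexenone ester A3.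
- Merits: both component reactions are well known, C5 and the trans C4 centre come from catalysis, and the carbocycle is reached in very few steps.
- Weak points: A3 has a ketone at C3 and an ester on C4. The benzofuran must then be added as a hindered aryl nucleophile (its C5 lies between two oxygens) to a vinylogous β-keto ester that organometallics deprotonate. The resulting tertiary hydroxyl must be removed with the alkene left at C1=C2 and C3 set trans, and the ester must become an aryl ketone between two aryl-bearing carbons.
- Comparison: this road is better in the certainty of its ring-forming step and in step count to a carbocycle. The chosen plan sets against it that both aryl–carbon bonds are made on open-chain compounds, and that C3 and C4 are set in the ring closure itself without redox work at C3.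

**Alternative 2:** The ring is cut at C2–C3 and C4–C5, a Diels–Alder reaction with the aryl groups exchanged between the partners. Silyl diene A4 carries the C5 aryl group and 2′-hydroxychalcone A5 carries the benzofuran on its β-carbon. A chiral borate Lewis acid, made from a triaryl borate and an enantiopure biaryl diol, would give cycloadduct A6 with the alkene at C6=C1 and silicon on C2. Protodesilylation of the allylsilane then moves the alkene to C1=C2.
- Merits: boron-catalysed cycloaddition of 2′-hydroxychalcones is established for this family, is convergent and forms two C–C bonds with absolute control. Its precedent is stronger than that of the chosen key step.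
- Weak points: the β-aryl group of A5 is a di-ortho-oxygenated benzofuran-5-yl, twisted and hindered. The 1-aryl-3-methyl-4-silyl diene is less reactive than a simple dehydroprenyl diene. Exo selectivity is needed for the all-trans product, and the protodesilylation needs acid among MOM ethers. A5 also needs a C5-functionalised benzofuran, so the regiochemical work spent on 22 is not saved.
- Comparison: the chosen plan offers trans,trans stereochemistry by equilibration instead of kinetic endo/exo control and needs no alkene transposition. It must set against Alternative 2 the risk of an untested step, which is why a cycloaddition of normal polarity is kept as its fallback.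

**Alternative 3:** Three bonds of the benzofuran benzene ring are cut (C4–C5, C6–C7, C3a–C4), a photochemical Danheiser benzannulation. Irradiation of diazoketone A7 gives a ketene by Wolff rearrangement. This adds to siloxyalkyne A8, and four-electron opening followed by six-electron closure onto furan C3 gives A9, the target skeleton with 4-OH free and 6-O silylated.
- Merits: the oxygenation pattern of the benzofuran follows from the mechanism. In this respect it is better than the chosen route, which spends steps 9 to 12 and 14 on the same distinction.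
- Weak points: A8 must already hold the complete cyclohexene with all three stereocentres and an ynol ether at C3, so the central problem is moved into a precursor with no short route. The photolysis also has to tolerate two dialkoxyaryl ketone chromophores and an enolisable ketone beside a ketene.
- Comparison: this road is superior for the heteroaromatic part and inferior for the carbocycle. The chosen plan sets against it a longer but routine directed-metalation route to 22 and a key step that builds the ring and two stereocentres.

Key step: step 16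

## Route

Assumptions:
- The geometry of the C2=C3 double bond in 6, 10, 11 and 12 (E is drawn) is of no consequence, because that carbon becomes tetrahedral in 24 and returns as the ring alkene in step 16.
- Compounds 10 and 11 are carried as both epimers at the carbinol carbon, and 24 as both epimers at its quaternary carbon.
- Quinone methides 23 and 25 are the (2E) and (2Z) isomers of one constitution; both are drawn with the (5Z) exocyclic geometry (vinyl group syn to the ring carbonyl) that electrocyclic closure needs and that electrocyclic opening delivers.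

Step 1
Reactants: 1 2,4-dihydroxybenzaldehyde
Product: 2 2,4-bis(methoxymethoxy)benzaldehyde
Conditions: NaH, MOMCl, DMF, 0 °C to rt
Reagents that add atoms: chloromethyl methyl ether (MOMCl), COCCl
Why: O-alkylation of both phenoxides (Williamson ether synthesis); the sodium salt is used because the 2-OH is hydrogen-bonded to the aldehyde and reacts sluggishly with amine bases.

Step 2
Reactants: 2 2,4-bis(methoxymethoxy)benzaldehyde
Product: 3 (2E)-3-[2,4-bis(methoxymethoxy)phenyl]prop-2-enal
Conditions: Ph3P=CHCHO, toluene, 80 °C
Reagents that add atoms: (triphenylphosphoranylidene)acetaldehyde, O=CC=P(c1ccccc1)(c1ccccc1)c1ccccc1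
Why: Wittig two-carbon homologation with a stabilised ylide should give the E-enal; the product is a poorer electrophile than 2, which limits a second homologation.

Step 3
Reactants: 4 ethyl 3-methylbut-2-enoate
Product: 5 tert-butyl[(1-ethoxy-3-methylbuta-1,3-dien-1-yl)oxy]dimethylsilane
Conditions: LiN(i-Pr)2, THF, −78 °C; TBSCl, DMPU, −78 °C to rt
Reagents that add atoms: tert-butyldimethylsilyl chloride (TBSCl), CC(C)(C)[Si](C)(C)Cl
Why: kinetic γ-deprotonation of the enoate and O-silylation of the extended enolate give the silyl dienolate (silyl ketene acetal formation), used after distillation.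

Step 4
Reactants: 3 (2E)-3-[2,4-bis(methoxymethoxy)phenyl]prop-2-enal; 5 tert-butyl[(1-ethoxy-3-methylbuta-1,3-dien-1-yl)oxy]dimethylsilane
Product: 6 ethyl (2E,5S)-5-[2,4-bis(methoxymethoxy)phenyl]-3-methyl-7-oxohept-2-enoate
Conditions: (S)-2-[diphenyl(trimethylsilyloxy)methyl]pyrrolidine (20 mol %), 4-nitrobenzoic acid (20 mol %), H2O (3 equiv), CH2Cl2, 0 °C
Reagents that add atoms: none
Why: iminium-catalysed vinylogous Mukaiyama–Michael addition, a known reaction of acyclic silyl dienolates with enals; the γ-carbon of 5 attacks the β-carbon of the E-iminium ion on the face opposite the diphenyl(silyloxy)methyl group, which for the (S)-catalyst sets (S)-C5. The selectivity needed is γ- over α-attack, favoured by the bulky iminium ion and the extended dienolate; water takes up the silyl group.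

Step 5
Reactants: 7 4-bromobenzene-1,3-diol
Product: 8 1-bromo-2,4-bis(methoxymethoxy)benzene
Conditions: MOMCl, i-Pr2NEt, CH2Cl2, 0 °C to rt
Reagents that add atoms: chloromethyl methyl ether (MOMCl), COCCl
Why: routine O-alkylation of both phenols to the MOM ethers.

Step 6
Reactants: 8 1-bromo-2,4-bis(methoxymethoxy)benzene; 6 ethyl (2E,5S)-5-[2,4-bis(methoxymethoxy)phenyl]-3-methyl-7-oxohept-2-enoate
Product: 10 ethyl (2E,5S)-5,7-bis[2,4-bis(methoxymethoxy)phenyl]-7-hydroxy-3-methylhept-2-enoate (both C7 epimers), via aryllithium 9 (not isolated)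
Conditions: n-BuLi, THF, −78 °C; then 6, −78 °C; aq NH4Cl
Reagents that add atoms: none
Why: bromine–lithium exchange gives aryllithium 9, held by the ortho MOM ether, which should add to the aldehyde far faster than to the β,β-disubstituted enoate at −78 °C (1,2-addition of an organolithium). The carbinol centre forms without control and is erased in step 8.

Step 7
Reactants: 10 ethyl (2E,5S)-5,7-bis[2,4-bis(methoxymethoxy)phenyl]-7-hydroxy-3-methylhept-2-enoate
Product: 11 (2E,5S)-5,7-bis[2,4-bis(methoxymethoxy)phenyl]-3-methylhept-2-ene-1,7-diol (both C7 epimers)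
Conditions: i-Bu2AlH (4 equiv), CH2Cl2, −78 °C
Reagents that add atoms: none
Why: 1,2-reduction of the conjugated ester to the allylic alcohol by the aluminium hydride; the secondary alkoxide is a spectator.

Step 8
Reactants: 11 (2E,5S)-5,7-bis[2,4-bis(methoxymethoxy)phenyl]-3-methylhept-2-ene-1,7-diol
Product: 12 (2E,5S)-5,7-bis[2,4-bis(methoxymethoxy)phenyl]-3-methyl-7-oxohept-2-enal
Conditions: Dess–Martin periodinane, NaHCO3, CH2Cl2, 0 °C to rt
Reagents that add atoms: none
Why: Dess–Martin oxidation takes the benzylic carbinol to the aryl ketone and the allylic alcohol to the enal in one operation; the buffer protects the MOM ethers and C5 is not epimerisable.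

Step 9
Reactants: 13 benzene-1,3,5-triol (phloroglucinol)
Product: 14 3,5-bis(methoxymethoxy)phenol
Conditions: MOMCl (2.0 equiv), i-Pr2NEt, DMF, 0 °C
Reagents that add atoms: chloromethyl methyl ether (MOMCl), COCCl
Why: statistical O-alkylation; the bis-ether is separated from the mono- and tris-ethers by chromatography.

Step 10
Reactants: 14 3,5-bis(methoxymethoxy)phenol
Product: 15 [3,5-bis(methoxymethoxy)phenoxy]tri(propan-2-yl)silane
Conditions: TIPSCl, imidazole, DMF, rt
Reagents that add atoms: chlorotri(propan-2-yl)silane (TIPSCl), CC(C)[Si](Cl)(C(C)C)C(C)C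
Why: routine silylation of the remaining phenol with a bulky silyl group that neither directs metalation nor is lost in dilute acid.

Step 11
Reactants: 15 [3,5-bis(methoxymethoxy)phenoxy]tri(propan-2-yl)silane
Product: 17 [4-iodo-3,5-bis(methoxymethoxy)phenoxy]tri(propan-2-yl)silane, via aryllithium 16 (not isolated)
Conditions: n-BuLi, THF, 0 °C; I2, −78 °C to rt
Reagents that add atoms: iodine, II
Why: directed ortho-metalation at the carbon flanked by both MOM ethers (cooperative direction), the silyl ether shielding its own ortho positions; iodine quench gives the aryl iodide.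

Step 12
Reactants: 17 [4-iodo-3,5-bis(methoxymethoxy)phenoxy]tri(propan-2-yl)silane
Product: 18 2-iodo-5-{[tri(propan-2-yl)silyl]oxy}benzene-1,3-diol
Conditions: HCl (1.25 M in MeOH), 0 °C to rt
Reagents that add atoms: none
Why: acid-catalysed transacetalisation to methanol removes both MOM ethers; the aryl triisopropylsilyl ether should be stable to dilute methanolic acid.

Step 13
Reactants: 19 3-ethynylphenol
Product: 20 (3-ethynylphenoxy)tri(propan-2-yl)silane
Conditions: TIPSCl, imidazole, DMF, rt
Reagents that add atoms: chlorotri(propan-2-yl)silane (TIPSCl), CC(C)[Si](Cl)(C(C)C)C(C)C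
Why: routine phenol silylation; the terminal alkyne is untouched.

Step 14
Reactants: 18 2-iodo-5-{[tri(propan-2-yl)silyl]oxy}benzene-1,3-diol; 20 (3-ethynylphenoxy)tri(propan-2-yl)silane
Product: 22 6-{[tri(propan-2-yl)silyl]oxy}-2-(3-{[tri(propan-2-yl)silyl]oxy}phenyl)-1-benzofuran-4-ol, via alkynylresorcinol 21 (not isolated)
Conditions: PdCl2(PPh3)2 (5 mol %), CuI (10 mol %), Et3N, DMF, 60 °C, degassed
Reagents that add atoms: none
Why: Sonogashira coupling followed in the same flask by 5-endo-dig addition of an ortho hydroxyl to the activated alkyne (the standard ortho-iodophenol route to 2-arylbenzofurans). The two hydroxyls of 18 are equivalent, so either closure leaves the other as the free 4-OH with the silyl ether at O6.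

Step 15
Reactants: 12 (2E,5S)-5,7-bis[2,4-bis(methoxymethoxy)phenyl]-3-methyl-7-oxohept-2-enal; 22 6-{[tri(propan-2-yl)silyl]oxy}-2-(3-{[tri(propan-2-yl)silyl]oxy}phenyl)-1-benzofuran-4-ol
Product: 24 (3S)-1,3-bis[2,4-bis(methoxymethoxy)phenyl]-4-[2-methyl-5-{[tri(propan-2-yl)silyl]oxy}-8-(3-{[tri(propan-2-yl)silyl]oxy}phenyl)-2H-furo[2,3-h]chromen-2-yl]butan-1-one (both epimers at chromene C2), via (2E)-quinone methide 23 (not isolated)
Conditions: ethylenediammonium diacetate (20 mol %), toluene, 100 °C
Reagents that add atoms: none
Why: amine-catalysed Knoevenagel-type condensation of the enal at C5, the only free position ortho to the 4-OH, gives quinone methide 23, which keeps the (2E) chain geometry of 12 and closes by oxa-6π electrocyclisation (formal [3+3] chromene synthesis of electron-rich phenols with β,β-disubstituted enals). In 23 the ketone arm is trans to the methide carbon and cannot reach it, so pyran closure is the only outlet; the quaternary centre forms as both epimers and both are used.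

Step 16
Reactants: 24 (3S)-1,3-bis[2,4-bis(methoxymethoxy)phenyl]-4-[2-methyl-5-{[tri(propan-2-yl)silyl]oxy}-8-(3-{[tri(propan-2-yl)silyl]oxy}phenyl)-2H-furo[2,3-h]chromen-2-yl]butan-1-one
Product: 26 [2,4-bis(methoxymethoxy)phenyl]{(1R,2R,6S)-6-[2,4-bis(methoxymethoxy)phenyl]-2-[4-hydroxy-6-{[tri(propan-2-yl)silyl]oxy}-2-(3-{[tri(propan-2-yl)silyl]oxy}phenyl)-1-benzofuran-5-yl]-4-methylcyclohex-3-en-1-yl}methanone, via (2Z)-quinone methide 25 (not isolated)
Conditions: Sc(OTf)3 (10 mol %), 2,6-di-tert-butyl-4-methylpyridine (20 mol %), 4 Å MS, 1,2-dichloroethane, 60 °C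
Reagents that add atoms: none
Why: Proposed new method: the O4–C1 bond of the 2,2-disubstituted chromene opens by retro-oxa-6π electrocyclisation, helped by Sc(OTf)3 on the emerging dienone oxygen, to a vinyl ortho-quinone methide; in its (2Z) isomer 25 the Sc-chelated enol of the aryl ketone adds through C4 to the exocyclic methide carbon C3, and proton transfer restores the aromatic benzofuran with its 4-OH. The closest known reaction types are the reversible thermal, photochemical and Lewis-acid opening of 2H-chromenes to ortho-quinone methides and the Michael addition of ketone enols or enolates to ortho-quinone methides; their intramolecular combination as a net isomerisation has not been shown. The cyclohexene closes 6-(enolexo)-exo-trig on the methide double bond, with C1=C2 already in place as the ring alkene. C3 and C4 are set relative to the fixed (5S) centre by a chair-like transition state in which the C5 aryl group, the enol and the benzofuranylidene unit are all equatorial, which gives the 3,4-trans-4,5-trans (3R,4R,5S) product. Both new centres stay correctable under the conditions (C4 by enolisation, C3 by retro-Michael and re-addition), so the all-equatorial isomer is also the thermodynamic end point. The chemoselectivity needed is that C–C bond formation outruns the 1,7-hydrogen shift or proton loss that would turn the methide into a dienylphenol; the Lewis acid raises the enol concentration so that 60 °C suffices, below the range of such shifts, and the hindered pyridine traps triflic acid that would cleave MOM ethers. Only 25, in which C6 is cis to C3 across C1=C2, can cyclise; opening in the other rotational sense leads to the (2E) isomer 23, which can only reclose to 24, and because reclosure interconverts both chromene epimers and both methide geometries the material funnels through 25. Attack at the other electrophilic carbon, C1, is excluded because it would close a four-membered ring.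

Step 17
Reactants: 26 [2,4-bis(methoxymethoxy)phenyl]{(1R,2R,6S)-6-[2,4-bis(methoxymethoxy)phenyl]-2-[4-hydroxy-6-{[tri(propan-2-yl)silyl]oxy}-2-(3-{[tri(propan-2-yl)silyl]oxy}phenyl)-1-benzofuran-5-yl]-4-methylcyclohex-3-en-1-yl}methanone
Product: 28 (2,4-dihydroxyphenyl){(1R,2R,6S)-6-(2,4-dihydroxyphenyl)-2-[4,6-dihydroxy-2-(3-hydroxyphenyl)-1-benzofuran-5-yl]-4-methylcyclohex-3-en-1-yl}methanone (CNP0221531.1), via triol 27 (not isolated)
Conditions: Bu4NF (2.5 equiv), THF, 0 °C; then HCl (3 M aq), MeOH, 40 °C
Reagents that add atoms: none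
Why: fluoride cleaves the two aryl silyl ethers at 0 °C, and acidifying the same flask with methanolic HCl removes the four MOM ethers by transacetalisation (standard desilylation and acetal cleavage). C4 already has its thermodynamic trans configuration, so neither medium can erode it, and the moderate temperature is chosen to keep the free phenols from adding to the ring alkene or the ketone.

## Compound list

1 | 2,4-dihydroxybenzaldehyde | O=Cc1ccc(O)cc1O | starting material
2 | 2,4-bis(methoxymethoxy)benzaldehyde | O=Cc1ccc(OCOC)cc1OCOC | intermediate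
3 | (2E)-3-[2,4-bis(methoxymethoxy)phenyl]prop-2-enal | O=C/C=C/c1ccc(OCOC)cc1OCOC | intermediate
4 | ethyl 3-methylbut-2-enoate | CCOC(=O)C=C(C)C | starting material
5 | tert-butyl[(1-ethoxy-3-methylbuta-1,3-dien-1-yl)oxy]dimethylsilane (mixture of ketene acetal geometries) | CCOC(=CC(C)=C)O[Si](C)(C)C(C)(C)C | intermediate
6 | ethyl (2E,5S)-5-[2,4-bis(methoxymethoxy)phenyl]-3-methyl-7-oxohept-2-enoate | CCOC(=O)/C=C(\C)C[C@H](c1ccc(OCOC)cc1OCOC)CC=O | intermediate
7 | 4-bromobenzene-1,3-diol | Oc1ccc(Br)c(O)c1 | starting material
8 | 1-bromo-2,4-bis(methoxymethoxy)benzene | COCOc1ccc(Br)c(OCOC)c1 | intermediate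
9 | [2,4-bis(methoxymethoxy)phenyl]lithium (not isolated) | [Li]c1ccc(OCOC)cc1OCOC | intermediate
10 | ethyl (2E,5S)-5,7-bis[2,4-bis(methoxymethoxy)phenyl]-7-hydroxy-3-methylhept-2-enoate (both C7 epimers) | CCOC(=O)/C=C(\C)C[C@H](c1ccc(OCOC)cc1OCOC)CC(O)c1ccc(OCOC)cc1OCOC | intermediate
11 | (2E,5S)-5,7-bis[2,4-bis(methoxymethoxy)phenyl]-3-methylhept-2-ene-1,7-diol (both C7 epimers) | OC/C=C(\C)C[C@H](c1ccc(OCOC)cc1OCOC)CC(O)c1ccc(OCOC)cc1OCOC | intermediate
12 | (2E,5S)-5,7-bis[2,4-bis(methoxymethoxy)phenyl]-3-methyl-7-oxohept-2-enal | O=C/C=C(\C)C[C@H](c1ccc(OCOC)cc1OCOC)CC(=O)c1ccc(OCOC)cc1OCOC | intermediate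
13 | benzene-1,3,5-triol (phloroglucinol) | Oc1cc(O)cc(O)c1 | starting material
14 | 3,5-bis(methoxymethoxy)phenol | COCOc1cc(O)cc(OCOC)c1 | intermediate
15 | [3,5-bis(methoxymethoxy)phenoxy]tri(propan-2-yl)silane | COCOc1cc(OCOC)cc(O[Si](C(C)C)(C(C)C)C(C)C)c1 | intermediate
16 | [2,6-bis(methoxymethoxy)-4-{[tri(propan-2-yl)silyl]oxy}phenyl]lithium (not isolated) | [Li]c1c(OCOC)cc(O[Si](C(C)C)(C(C)C)C(C)C)cc1OCOC | intermediate
17 | [4-iodo-3,5-bis(methoxymethoxy)phenoxy]tri(propan-2-yl)silane | COCOc1cc(O[Si](C(C)C)(C(C)C)C(C)C)cc(OCOC)c1I | intermediate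
18 | 2-iodo-5-{[tri(propan-2-yl)silyl]oxy}benzene-1,3-diol | Oc1cc(O[Si](C(C)C)(C(C)C)C(C)C)cc(O)c1I | intermediate
19 | 3-ethynylphenol | C#Cc1cccc(O)c1 | starting material
20 | (3-ethynylphenoxy)tri(propan-2-yl)silane | C#Cc1cccc(O[Si](C(C)C)(C(C)C)C(C)C)c1 | intermediate
21 | 5-{[tri(propan-2-yl)silyl]oxy}-2-[(3-{[tri(propan-2-yl)silyl]oxy}phenyl)ethynyl]benzene-1,3-diol (not isolated) | Oc1cc(O[Si](C(C)C)(C(C)C)C(C)C)cc(O)c1C#Cc1cccc(O[Si](C(C)C)(C(C)C)C(C)C)c1 | intermediate
22 | 6-{[tri(propan-2-yl)silyl]oxy}-2-(3-{[tri(propan-2-yl)silyl]oxy}phenyl)-1-benzofuran-4-ol | Oc1cc(O[Si](C(C)C)(C(C)C)C(C)C)cc2oc(-c3cccc(O[Si](C(C)C)(C(C)C)C(C)C)c3)cc12 | intermediate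
23 | (5Z)-5-[(2E,5S)-5,7-bis[2,4-bis(methoxymethoxy)phenyl]-3-methyl-7-oxohept-2-en-1-ylidene]-6-{[tri(propan-2-yl)silyl]oxy}-2-(3-{[tri(propan-2-yl)silyl]oxy}phenyl)-1-benzofuran-4(5H)-one (vinyl ortho-quinone methide with the methyl group cis to the methide carbon; not isolated) | C/C(C[C@H](c1ccc(OCOC)cc1OCOC)CC(=O)c1ccc(OCOC)cc1OCOC)=C\C=C1/C(=O)c2cc(-c3cccc(O[Si](C(C)C)(C(C)C)C(C)C)c3)oc2C=C1O[Si](C(C)C)(C(C)C)C(C)C | intermediate
24 | (3S)-1,3-bis[2,4-bis(methoxymethoxy)phenyl]-4-[2-methyl-5-{[tri(propan-2-yl)silyl]oxy}-8-(3-{[tri(propan-2-yl)silyl]oxy}phenyl)-2H-furo[2,3-h]chromen-2-yl]butan-1-one (both epimers at chromene C2) | CC1(C[C@H](c2ccc(OCOC)cc2OCOC)CC(=O)c2ccc(OCOC)cc2OCOC)C=Cc2c(O[Si](C(C)C)(C(C)C)C(C)C)cc3oc(-c4cccc(O[Si](C(C)C)(C(C)C)C(C)C)c4)cc3c2O1 | intermediate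
25 | (5Z)-5-[(2Z,5S)-5,7-bis[2,4-bis(methoxymethoxy)phenyl]-3-methyl-7-oxohept-2-en-1-ylidene]-6-{[tri(propan-2-yl)silyl]oxy}-2-(3-{[tri(propan-2-yl)silyl]oxy}phenyl)-1-benzofuran-4(5H)-one (vinyl ortho-quinone methide with the keto side chain cis to the methide carbon; not isolated) | C/C(C[C@H](c1ccc(OCOC)cc1OCOC)CC(=O)c1ccc(OCOC)cc1OCOC)=C/C=C1\C(=O)c2cc(-c3cccc(O[Si](C(C)C)(C(C)C)C(C)C)c3)oc2C=C1O[Si](C(C)C)(C(C)C)C(C)C | intermediate
26 | [2,4-bis(methoxymethoxy)phenyl]{(1R,2R,6S)-6-[2,4-bis(methoxymethoxy)phenyl]-2-[4-hydroxy-6-{[tri(propan-2-yl)silyl]oxy}-2-(3-{[tri(propan-2-yl)silyl]oxy}phenyl)-1-benzofuran-5-yl]-4-methylcyclohex-3-en-1-yl}methanone | CC1=C[C@@H](c2c(O[Si](C(C)C)(C(C)C)C(C)C)cc3oc(-c4cccc(O[Si](C(C)C)(C(C)C)C(C)C)c4)cc3c2O)[C@H](C(=O)c2ccc(OCOC)cc2OCOC)[C@@H](c2ccc(OCOC)cc2OCOC)C1 | intermediate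
27 | [2,4-bis(methoxymethoxy)phenyl]{(1R,2R,6S)-6-[2,4-bis(methoxymethoxy)phenyl]-2-[4,6-dihydroxy-2-(3-hydroxyphenyl)-1-benzofuran-5-yl]-4-methylcyclohex-3-en-1-yl}methanone (not isolated) | CC1=C[C@@H](c2c(O)cc3oc(-c4cccc(O)c4)cc3c2O)[C@H](C(=O)c2ccc(OCOC)cc2OCOC)[C@@H](c2ccc(OCOC)cc2OCOC)C1 | intermediate
28 | (2,4-dihydroxyphenyl){(1R,2R,6S)-6-(2,4-dihydroxyphenyl)-2-[4,6-dihydroxy-2-(3-hydroxyphenyl)-1-benzofuran-5-yl]-4-methylcyclohex-3-en-1-yl}methanone (CNP0221531.1) | CC1=C[C@@H](c2c(O)cc3oc(-c4cccc(O)c4)cc3c2O)[C@H](C(=O)c2ccc(O)cc2O)[C@@H](c2ccc(O)cc2O)C1 | target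

## Step count and risks

Total step count: 17. Longest linear sequence: 9 steps (steps 1, 2, 4, 6, 7, 8, 15, 16, 17).

**Step 16 (key step, proposed new method).**
- What may go wrong: the quinone methide, in either geometry, may be drained by 1,7-hydrogen shift or proton loss to a dienylphenol. The Lewis acid may strip MOM ethers or ionise the chromene towards Friedel–Crafts closure on the C5 aryl ring. The equilibrium may also stay on the side of 24, because ring closure places C3 next to the bulky 6-silyloxy group.
- Fallback (known chemistry): the enantioselective boron-catalysed Diels–Alder reaction of a 2′-hydroxychalcone with a dehydroprenyl diene, the established entry to this class of cyclohexenes. It sets out from 22 and 2 and returns to the route at 28.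
- Diene: 22 is formylated at C5, the only position ortho to its free hydroxyl (MgCl2, Et3N, paraformaldehyde, MeCN, reflux), to give 4-hydroxy-6-{[tri(propan-2-yl)silyl]oxy}-2-(3-{[tri(propan-2-yl)silyl]oxy}phenyl)-1-benzofuran-5-carbaldehyde F1. MOMCl and i-Pr2NEt give its 4-O-methoxymethyl ether F2. Horner–Wadsworth–Emmons olefination with diethyl (2-methylallyl)phosphonate (n-BuLi, THF) gives the 5-[(1E)-3-methylbuta-1,3-dien-1-yl]benzofuran F3.
- Dienophile: commercial 2,4-dihydroxyacetophenone is protected at its non-chelated 4-OH (MOMCl, K2CO3, acetone) to 1-[2-hydroxy-4-(methoxymethoxy)phenyl]ethan-1-one F4. Claisen–Schmidt condensation of F4 with 2 (KOH, EtOH) gives (2E)-3-[2,4-bis(methoxymethoxy)phenyl]-1-[2-hydroxy-4-(methoxymethoxy)phenyl]prop-2-en-1-one F5.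
- Cycloaddition: F3 and F5 are combined with B(OPh)3 and the BINOL enantiomer that leads to the (3R,4R,5S) series (PhCF3, rt). This gives the cycloadduct [2-hydroxy-4-(methoxymethoxy)phenyl]{(1R,2R,6S)-6-[2,4-bis(methoxymethoxy)phenyl]-2-[4-(methoxymethoxy)-6-{[tri(propan-2-yl)silyl]oxy}-2-(3-{[tri(propan-2-yl)silyl]oxy}phenyl)-1-benzofuran-5-yl]-4-methylcyclohex-3-en-1-yl}methanone F6, whose exo (all-trans) isomer is separated from the endo isomer. The fluoride-then-acid sequence of step 17 converts F6 into 28.

**Step 15.**
- What may go wrong: slow C-alkylation at the hindered C5 (flanked by the hydroxyl and the silyl ether), with keto-enal 12 diverted into self-condensation or enamine chemistry at its aryl ketone.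
- Fallback: a boron template on the phenol replaces iminium activation of the enal. It sets out from 12 and 22 and returns at 24. Compounds 22 and 12 are heated with PhB(OH)2 and propionic acid in toluene with removal of water. This gives cyclic phenylboronate F7: a 2-phenyl-4H-1,3,2-dioxaborinine ring spanning O4 and C5 of the benzofuran of 22, carrying at its C4 the (4S)-4,6-bis[2,4-bis(methoxymethoxy)phenyl]-2-methyl-6-oxohex-1-enyl chain. In F7 boron has delivered the aldehyde carbon to C5 intramolecularly. Further heating extrudes phenylboronic anhydride and releases the (2E)-quinone methide 23, which closes to 24.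

**Step 12.**
- What may go wrong: protodeiodination of the very electron-rich aryl iodide in acid, or partial loss of the silyl ether. The sluggish oxidative addition of 18 in step 14 is a related concern.
- Fallback: the order is changed so that the iodine has been used before any acid is applied. It sets out from 17 and 20 and returns at 22. Sonogashira coupling of 17 with 20 (PdCl2(PPh3)2, CuI, Et3N, 60 °C) gives tri(propan-2-yl){3,5-bis(methoxymethoxy)-4-[(3-{[tri(propan-2-yl)silyl]oxy}phenyl)ethynyl]phenoxy}silane F8. Methanolic HCl at 0 °C removes the two MOM ethers to give 21, now isolated. CuI and Et3N in DMF at 60 °C close 21 to 22.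

**Step 6.**
- What may go wrong: deprotonation of the enolisable aldehyde by the basic aryllithium (recovered 6 and aldol products), or competing attack on the enoate.
- Fallback: a neutral, aldehyde-selective arylation with a boronic acid. It sets out from 8 (through 9) and 6 and returns at 10. Aryllithium 9 is quenched with B(OMe)3 and hydrolysed to [2,4-bis(methoxymethoxy)phenyl]boronic acid F9. F9 adds to 6 under Rh(acac)(CO)2 and 1,1′-bis(diphenylphosphino)ferrocene in 1,2-dimethoxyethane–water at 80 °C to give 10.

## Further compounds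

F1 | step 16 | 4-hydroxy-6-{[tri(propan-2-yl)silyl]oxy}-2-(3-{[tri(propan-2-yl)silyl]oxy}phenyl)-1-benzofuran-5-carbaldehyde | O=Cc1c(O[Si](C(C)C)(C(C)C)C(C)C)cc2oc(-c3cccc(O[Si](C(C)C)(C(C)C)C(C)C)c3)cc2c1O
F2 | step 16 | 4-(methoxymethoxy)-6-{[tri(propan-2-yl)silyl]oxy}-2-(3-{[tri(propan-2-yl)silyl]oxy}phenyl)-1-benzofuran-5-carbaldehyde | O=Cc1c(O[Si](C(C)C)(C(C)C)C(C)C)cc2oc(-c3cccc(O[Si](C(C)C)(C(C)C)C(C)C)c3)cc2c1OCOC
F3 | step 16 | 4-(methoxymethoxy)-5-[(1E)-3-methylbuta-1,3-dien-1-yl]-6-{[tri(propan-2-yl)silyl]oxy}-2-(3-{[tri(propan-2-yl)silyl]oxy}phenyl)-1-benzofuran | C=C(C)/C=C/c1c(O[Si](C(C)C)(C(C)C)C(C)C)cc2oc(-c3cccc(O[Si](C(C)C)(C(C)C)C(C)C)c3)cc2c1OCOC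
F4 | step 16 | 1-[2-hydroxy-4-(methoxymethoxy)phenyl]ethan-1-one | CC(=O)c1ccc(OCOC)cc1O
F5 | step 16 | (2E)-3-[2,4-bis(methoxymethoxy)phenyl]-1-[2-hydroxy-4-(methoxymethoxy)phenyl]prop-2-en-1-one | O=C(/C=C/c1ccc(OCOC)cc1OCOC)c1ccc(OCOC)cc1O
F6 | step 16 | [2-hydroxy-4-(methoxymethoxy)phenyl]{(1R,2R,6S)-6-[2,4-bis(methoxymethoxy)phenyl]-2-[4-(methoxymethoxy)-6-{[tri(propan-2-yl)silyl]oxy}-2-(3-{[tri(propan-2-yl)silyl]oxy}phenyl)-1-benzofuran-5-yl]-4-methylcyclohex-3-en-1-yl}methanone | CC1=C[C@@H](c2c(O[Si](C(C)C)(C(C)C)C(C)C)cc3oc(-c4cccc(O[Si](C(C)C)(C(C)C)C(C)C)c4)cc3c2OCOC)[C@H](C(=O)c2ccc(OCOC)cc2O)[C@@H](c2ccc(OCOC)cc2OCOC)C1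
F7 | step 15 | cyclic phenylboronate of the ortho-hydroxyalkylation adduct of 22 and 12: 2-phenyl-4H-1,3,2-dioxaborinine fused across O4/C5 of the benzofuran and bearing at its C4 the (4S)-4,6-bis[2,4-bis(methoxymethoxy)phenyl]-2-methyl-6-oxohex-1-enyl chain | CC(C[C@H](c1ccc(OCOC)cc1OCOC)CC(=O)c1ccc(OCOC)cc1OCOC)=CC1OB(c2ccccc2)Oc2c1c(O[Si](C(C)C)(C(C)C)C(C)C)cc1oc(-c3cccc(O[Si](C(C)C)(C(C)C)C(C)C)c3)cc21
F8 | step 12 | tri(propan-2-yl){3,5-bis(methoxymethoxy)-4-[(3-{[tri(propan-2-yl)silyl]oxy}phenyl)ethynyl]phenoxy}silane | COCOc1cc(O[Si](C(C)C)(C(C)C)C(C)C)cc(OCOC)c1C#Cc1cccc(O[Si](C(C)C)(C(C)C)C(C)C)c1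
F9 | step 6 | [2,4-bis(methoxymethoxy)phenyl]boronic acid | OB(O)c1ccc(OCOC)cc1OCOC
A1 | alternative 1 | methyl 4-(dimethoxyphosphoryl)-3-oxobutanoate | COC(=O)CC(=O)CP(=O)(OC)OC
A2 | alternative 1 | (3E)-4-[2,4-bis(methoxymethoxy)phenyl]but-3-en-2-one | CC(=O)/C=C/c1ccc(OCOC)cc1OCOC
A3 | alternative 1 | methyl (1R,6S)-6-[2,4-bis(methoxymethoxy)phenyl]-4-methyl-2-oxocyclohex-3-ene-1-carboxylate | CC1=CC(=O)[C@H](C(=O)OC)[C@@H](c2ccc(OCOC)cc2OCOC)C1
A4 | alternative 2 | {(1E,3E)-4-[2,4-bis(methoxymethoxy)phenyl]-2-methylbuta-1,3-dien-1-yl}trimethylsilane | C[Si](C)(C)/C=C(C)/C=C/c1ccc(OCOC)cc1OCOC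
A5 | alternative 2 | (2E)-3-{4,6-bis(methoxymethoxy)-2-[3-(methoxymethoxy)phenyl]-1-benzofuran-5-yl}-1-[2-hydroxy-4-(methoxymethoxy)phenyl]prop-2-en-1-one | O=C(/C=C/c1c(OCOC)cc2oc(-c3cccc(OCOC)c3)cc2c1OCOC)c1ccc(OCOC)cc1O
A6 | alternative 2 | [2-hydroxy-4-(methoxymethoxy)phenyl]{6-[2,4-bis(methoxymethoxy)phenyl]-2-{4,6-bis(methoxymethoxy)-2-[3-(methoxymethoxy)phenyl]-1-benzofuran-5-yl}-4-methyl-3-(trimethylsilyl)cyclohex-4-en-1-yl}methanone (configuration as in the SMILES) | CC1=C[C@H](c2ccc(OCOC)cc2OCOC)[C@@H](C(=O)c2ccc(OCOC)cc2O)[C@H](c2c(OCOC)cc3oc(-c4cccc(OCOC)c4)cc3c2OCOC)[C@@H]1[Si](C)(C)C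
A7 | alternative 3 | 2-diazo-1-{5-[3-(methoxymethoxy)phenyl]furan-2-yl}ethan-1-one | [N-]=[N+]=CC(=O)c1ccc(-c2cccc(OCOC)c2)o1
A8 | alternative 3 | [2,4-bis(methoxymethoxy)phenyl]{6-[2,4-bis(methoxymethoxy)phenyl]-4-methyl-2-({[tri(propan-2-yl)silyl]oxy}ethynyl)cyclohex-3-en-1-yl}methanone (configuration as in the SMILES) | CC1=C[C@@H](C#CO[Si](C(C)C)(C(C)C)C(C)C)[C@H](C(=O)c2ccc(OCOC)cc2OCOC)[C@@H](c2ccc(OCOC)cc2OCOC)C1
A9 | alternative 3 | [2,4-bis(methoxymethoxy)phenyl]{(1R,2R,6S)-6-[2,4-bis(methoxymethoxy)phenyl]-2-{4-hydroxy-2-[3-(methoxymethoxy)phenyl]-6-{[tri(propan-2-yl)silyl]oxy}-1-benzofuran-5-yl}-4-methylcyclohex-3-en-1-yl}methanone | CC1=C[C@@H](c2c(O[Si](C(C)C)(C(C)C)C(C)C)cc3oc(-c4cccc(OCOC)c4)cc3c2O)[C@H](C(=O)c2ccc(OCOC)cc2OCOC)[C@@H](c2ccc(OCOC)cc2OCOC)C1
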